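**Retrosynthetic overview**

1. Ring E last: target 17 ⇒ tetracyclic lactone 12 + (S)-methylsuccinic anhydride 13 (Friedel–Crafts acylation at C3, then CBS reduction and lactonisation; C20 from the chiral pool, C18 by reagent control).
2. Ring C: 12 ⇒ butenolide 10, C1–C12 bond by intramolecular Friedel–Crafts Michael addition (sets C12 and C13).
3. Ring D (key step): 10 ⇒ aldehyde 6 + ethyl 2-(bromomethyl)acrylate 7. The C11–C12 bond comes from a chromium 2-carboxyallyl nucleophile (a methacrylate homoenolate equivalent) adding to the aldehyde under catalyst control of C11; C12 reacts first as donor and, after alkene migration, as acceptor.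
4. Ring B: 6 ⇒ enal 5, C9–C9a bond by organocatalytic intramolecular Friedel–Crafts alkylation (sets C9 and C10); 5 ⇒ pyrrole 1 + 6-bromohex-1-ene 2 + 2-ethylacrolein 4.
5. Order of ring formation: A (purchased pyrrole) → B → D → C → E.

Assumption: atoms are numbered as in tuberostemonine (ring A pyrrole C1, C2, C3, N4, C9a; ring B C5–C9; ring C C9–C12 with C1 and C9a; ring D lactone C11–O–C14–C13–C12; ring E lactone C18–C21; ethyl C16–C17; methyls C15 and C22), which makes the target 9R,10R,11R,12S,13S,18R,20S; step 3 is written for the cinchona amine that gives the drawn configuration; the absolute sense of every other chiral catalyst is taken from its closest literature model, and the antipodal catalyst would be used if the sense proved opposite.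

**Route**

Step 1
Reactants: 1 pyrrole; 2 6-bromohex-1-ene
Product: 3 1-(hex-5-en-1-yl)-1H-pyrrole
Conditions: KOH, DMSO, rt
Reagents that add atoms: none
Why: SN2 N-alkylation of potassium pyrrolide, whose ionic N–K pair in DMSO reacts at nitrogen and not at carbon.

Step 2
Reactants: 3 1-(hex-5-en-1-yl)-1H-pyrrole; 4 2-ethylacrolein (2-methylidenebutanal)
Product: 5 (2E)-2-ethyl-7-(1H-pyrrol-1-yl)hept-2-enal
Conditions: second-generation Hoveyda–Grubbs catalyst (5 mol %), 4 (6 equiv), CH2Cl2, 40 °C
Reagents that add atoms: none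
Why: Olefin cross-metathesis of a terminal alkene with a 2-substituted acrolein, driven by loss of ethene and giving the thermodynamically favoured E-trisubstituted enal.

Step 3
Reactants: 5 (2E)-2-ethyl-7-(1H-pyrrol-1-yl)hept-2-enal
Product: 6 (2R)-2-[(9R)-6,7,8,9-tetrahydro-5H-pyrrolo[1,2-a]azepin-9-yl]butanal
Conditions: 9-amino-9-deoxy-epi-quinidine or 9-amino-9-deoxy-epi-quinine (20 mol %, whichever pseudoenantiomer leads to the 9R,10R series), CF3CO2H (40 mol %), PhMe (0.02 M), 0 °C to rt
Reagents that add atoms: none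
Why: Proposed new method: the primary amine condenses with the α-branched enal to an iminium ion, the tethered pyrrole attacks C9 through its free α-carbon (7-exo-trig Friedel–Crafts alkylation) on the face left open by the cinchona scaffold (sets 9R), and the catalyst-bound enamine is then protonated under catalyst control (sets 10R); the closest known reactions are imidazolidinone-catalysed intramolecular pyrrole–enal cyclisations and cinchona-primary-amine Friedel–Crafts/protonation of α-branched enals.

Step 4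
Reactants: 6 (2R)-2-[(9R)-6,7,8,9-tetrahydro-5H-pyrrolo[1,2-a]azepin-9-yl]butanal; 7 ethyl 2-(bromomethyl)acrylate
Product: 9 (5S)-3-methylidene-5-{(1R)-1-[(9R)-6,7,8,9-tetrahydro-5H-pyrrolo[1,2-a]azepin-9-yl]propyl}oxolan-2-one, via silyl ether 8 (not isolated)
Conditions: CrCl2 (10 mol %), (S,S)-carbazole bis(oxazoline) ligand (11 mol %), Et3N (20 mol %), Mn powder (2 equiv), Me3SiCl (1.2 equiv), THF, rt; then Bu4NF, THF, 0 °C
Reagents that add atoms: none
Why: Divalent chromium (regenerated by Mn) inserts into the allylic C–Br bond and turns the doubly electrophilic acrylate into a nucleophilic 2-(ethoxycarbonyl)allylchromium, a methacrylate homoenolate equivalent, which adds to the aldehyde through a closed six-membered transition state (Nozaki–Hiyama-type 2-(alkoxycarbonyl)allylation) and so joins the two natural acceptor carbons C11 and C12; the chiral ligand on trivalent chromium selects the aldehyde face and must override the modest Felkin–Anh bias of C10 (the anti-Felkin carbinol is needed), and fluoride desilylation lets the alkoxide close ring D with loss of ethoxide.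

Step 5
Reactants: 9 (5S)-3-methylidene-5-{(1R)-1-[(9R)-6,7,8,9-tetrahydro-5H-pyrrolo[1,2-a]azepin-9-yl]propyl}oxolan-2-one
Product: 10 (5R)-3-methyl-5-{(1R)-1-[(9R)-6,7,8,9-tetrahydro-5H-pyrrolo[1,2-a]azepin-9-yl]propyl}furan-2(5H)-one
Conditions: RuHCl(CO)(PPh3)3 (5 mol %), PhMe, 80 °C
Reagents that add atoms: none
Why: Ruthenium hydride adds across the exocyclic alkene and β-hydride elimination toward C12 gives the more stable endocyclic conjugated butenolide (alkene isomerisation by hydrometalation/β-hydride elimination), making C12 an acceptor without touching C11.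

Step 6
Reactants: 10 (5R)-3-methyl-5-{(1R)-1-[(9R)-6,7,8,9-tetrahydro-5H-pyrrolo[1,2-a]azepin-9-yl]propyl}furan-2(5H)-one
Product: 12 tetracyclic lactone (rings A to D; 9R,10R,11R,12S,13S; C3–H), via aluminium enolate 11 (not isolated)
Conditions: Me2AlCl (2 equiv), CH2Cl2 (0.01 M), −78 to −20 °C; MeOH, −78 °C; aq. potassium sodium tartrate
Reagents that add atoms: none
Why: Me2AlCl activates the butenolide, and C1 is the only ring A carbon that can reach C12 (6-exo-trig intramolecular Friedel–Crafts Michael addition), adding on the lactone face that carries the tether so the ring fusion is cis (12S); the Wheland proton leaves as methane, so enolate 11 survives until it is protonated at −78 °C from its convex face, which places the C13 methyl on the concave side (13S).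

Step 7
Reactants: 12 tetracyclic lactone (rings A to D); 13 (S)-methylsuccinic anhydride
Product: 15 methyl (2S)-2-methyl-4-oxo-4-(C3 of tetracycle 12)butanoate, via keto acid 14 (not isolated)
Conditions: 13 premixed with AlCl3 (2.5 equiv), CH2Cl2, −20 to 0 °C; aq. work-up; then Me3SiCHN2, PhMe/MeOH, 0 °C
Reagents that add atoms: (trimethylsilyl)diazomethane, C[Si](C)(C)C=[N+]=[N-]
Why: Friedel–Crafts acylation at C3, the only free and most nucleophilic α-position of ring A, with the pyrrole opening the anhydride at the less hindered carbonyl remote from the methyl group, so the preformed 20S centre ends up next to the carboxyl, which is then methylated.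

Step 8
Reactants: 15 methyl (2S)-2-methyl-4-oxo-4-(C3 of tetracycle 12)butanoate
Product: 17 target (9R,10R,11R,12S,13S,18R,20S), via hydroxy ester 16 (not isolated)
Conditions: (S)-2-methyl-CBS-oxazaborolidine (20 mol %), catecholborane (1.5 equiv), PhMe, −40 to 0 °C; MeOH; then 2-hydroxypyridine (10 mol %), PhMe, 70 °C
Reagents that add atoms: none
Why: Corey–Bakshi–Shibata reduction with the pyrrolyl group as the large substituent gives the 18R carbinol (acetophenone model), and the γ-hydroxy ester closes ring E by acyl substitution with retention at C18 under neutral conditions that avoid ionising the pyrrolylcarbinol, giving the trans 18R,20S lactone.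

**Compound list**

1 | pyrrole | c1cc[nH]c1 | starting material
2 | 6-bromohex-1-ene | BrCCCCC=C | starting material
3 | 1-(hex-5-en-1-yl)-1H-pyrrole | C=CCCCCn1cccc1 | intermediate
4 | 2-ethylacrolein (2-methylidenebutanal) | CCC(=C)C=O | starting material
5 | (2E)-2-ethyl-7-(1H-pyrrol-1-yl)hept-2-enal | CC/C(C=O)=C\CCCCn1cccc1 | intermediate
6 | (2R)-2-[(9R)-6,7,8,9-tetrahydro-5H-pyrrolo[1,2-a]azepin-9-yl]butanal | CC[C@@H](C=O)[C@H]1CCCCn2cccc12 | intermediate
7 | ethyl 2-(bromomethyl)acrylate | C=C(CBr)C(=O)OCC | starting material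
8 | ethyl (4S,5R)-2-methylidene-5-[(9R)-6,7,8,9-tetrahydro-5H-pyrrolo[1,2-a]azepin-9-yl]-4-[(trimethylsilyl)oxy]heptanoate | CC[C@@H]([C@@H](O[Si](C)(C)C)CC(=C)C(=O)OCC)[C@H]1CCCCn2cccc12 | intermediate (not isolated)
9 | (5S)-3-methylidene-5-{(1R)-1-[(9R)-6,7,8,9-tetrahydro-5H-pyrrolo[1,2-a]azepin-9-yl]propyl}oxolan-2-one | CC[C@@H]([C@@H]1CC(=C)C(=O)O1)[C@H]1CCCCn2cccc12 | intermediate
10 | (5R)-3-methyl-5-{(1R)-1-[(9R)-6,7,8,9-tetrahydro-5H-pyrrolo[1,2-a]azepin-9-yl]propyl}furan-2(5H)-one | CC[C@@H]([C@@H]1C=C(C)C(=O)O1)[C@H]1CCCCn2cccc12 | intermediate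
11 | chloro(methyl)aluminium enolate (ketene acetal at C13=C14) of tetracycle 12 | CC[C@H]1[C@H]2OC(O[Al](C)Cl)=C(C)[C@H]2c2ccn3c2[C@@H]1CCCC3 | intermediate (not isolated)
12 | tetracyclic lactone, rings A to D of the target with H at C3 (9R,10R,11R,12S,13S; cis-fused ring D, C13 methyl cis to C1) | CC[C@H]1[C@H]2OC(=O)[C@@H](C)[C@H]2c2ccn3c2[C@@H]1CCCC3 | intermediate
13 | (S)-methylsuccinic anhydride ((3S)-3-methyloxolane-2,5-dione) | O=C1C[C@H](C)C(=O)O1 | starting material
14 | (2S)-2-methyl-4-oxo-4-(C3 of tetracycle 12)butanoic acid | CC[C@H]1[C@H]2OC(=O)[C@@H](C)[C@H]2c2cc(C(=O)C[C@H](C)C(=O)O)n3c2[C@@H]1CCCC3 | intermediate (not isolated)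
15 | methyl (2S)-2-methyl-4-oxo-4-(C3 of tetracycle 12)butanoate | CC[C@H]1[C@H]2OC(=O)[C@@H](C)[C@H]2c2cc(C(=O)C[C@H](C)C(=O)OC)n3c2[C@@H]1CCCC3 | intermediate
16 | methyl (2S,4R)-4-hydroxy-2-methyl-4-(C3 of tetracycle 12)butanoate | CC[C@H]1[C@H]2OC(=O)[C@@H](C)[C@H]2c2cc([C@H](O)C[C@H](C)C(=O)OC)n3c2[C@@H]1CCCC3 | intermediate (not isolated)
17 | CNP0232452.1 (9R,10R,11R,12S,13S,18R,20S) | CC[C@H]1[C@H]2OC(=O)[C@@H](C)[C@H]2c2cc([C@H]3C[C@H](C)C(=O)O3)n3c2[C@@H]1CCCC3 | target

**Step count and risks**

Total steps: 8. Longest linear sequence: 8.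

The three steps most likely to fail:

Step 3. The seven-membered ring, the α-branched enal and the C10 centre set by protonation are all untested together, so yield, ee and dr are uncertain. The fallback sets out from 3 and comes back at 6, with each centre set by an established method. Cross-metathesis of 3 with crotonaldehyde gives (2E)-7-(1H-pyrrol-1-yl)hept-2-enal F1. The second-generation MacMillan imidazolidinone salt then closes ring B on this α-unbranched enal to 2-[(9R)-6,7,8,9-tetrahydro-5H-pyrrolo[1,2-a]azepin-9-yl]acetaldehyde F2. Ag2O oxidation gives 2-[(9R)-6,7,8,9-tetrahydro-5H-pyrrolo[1,2-a]azepin-9-yl]acetic acid F3. Its pivaloyl mixed anhydride acylates lithiated (R)-4-benzyl-1,3-oxazolidin-2-one to the imide F4. NaHMDS/EtI alkylation, anti to the benzyl group of the chelated Z-enolate, sets 10R in the ethylated imide F5. LiBH4 gives (2R)-2-[(9R)-6,7,8,9-tetrahydro-5H-pyrrolo[1,2-a]azepin-9-yl]butan-1-ol F6, and Dess–Martin oxidation returns 6.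

Step 4. The catalyst has to work against the Felkin–Anh preference of a hindered α-branched aldehyde. The fallback sets out from 6 and comes back at 9, using a hydride instead of a carbon nucleophile to set C11. Zinc-mediated Barbier addition of 7 (THF/aq. NH4Cl) gives the C11-epimeric hydroxy ester F7. Dess–Martin oxidation gives the ketone F8. Reduction with (R)-2-methyl-CBS-oxazaborolidine/catecholborane gives the (4S)-hydroxy ester F9; hydride and carbon nucleophiles give opposite Felkin diastereomers, so substrate and reagent are now matched. F9 lactonises (2-hydroxypyridine, PhMe, 70 °C) to 9.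

Step 8. The electron-rich 2-acylpyrrole may reduce sluggishly or over-reduce, and the pyrrolylcarbinol can ionise and lose C18. The fallback sets out from 12 and comes back at 17, setting C18 by C–C bond formation and C20 by enolate alkylation. Vilsmeier–Haack formylation of 12 (POCl3, DMF) gives the 3-carbaldehyde F10. Addition of the zinc homoenolate IZnCH2CH2CO2Et, catalysed by Ti(OiPr)4 and a chiral bis-sulfonamide, gives the (18R)-hydroxy ester F11, which closes to the 22-nor bis-lactone F12. LiHMDS (2.1 equiv) at −78 °C followed by MeI (1.05 equiv) methylates the ring E enolate anti to the pyrrole (20S, trans). A quench at −78 °C with 2,6-di-tert-butylphenol re-protonates the ring D enolate from its convex face (13S) and gives 17.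

**Further compounds**

F1 | step 3 | (2E)-7-(1H-pyrrol-1-yl)hept-2-enal | O=C/C=C/CCCCn1cccc1
F2 | step 3 | 2-[(9R)-6,7,8,9-tetrahydro-5H-pyrrolo[1,2-a]azepin-9-yl]acetaldehyde | O=CC[C@H]1CCCCn2cccc12
F3 | step 3 | 2-[(9R)-6,7,8,9-tetrahydro-5H-pyrrolo[1,2-a]azepin-9-yl]acetic acid | OC(=O)C[C@H]1CCCCn2cccc12
F4 | step 3 | (4R)-4-benzyl-3-{2-[(9R)-6,7,8,9-tetrahydro-5H-pyrrolo[1,2-a]azepin-9-yl]acetyl}-1,3-oxazolidin-2-one | O=C(C[C@H]1CCCCn2cccc12)N1[C@H](Cc2ccccc2)COC1=O
F5 | step 3 | (4R)-4-benzyl-3-{(2R)-2-[(9R)-6,7,8,9-tetrahydro-5H-pyrrolo[1,2-a]azepin-9-yl]butanoyl}-1,3-oxazolidin-2-one | CC[C@@H](C(=O)N1[C@H](Cc2ccccc2)COC1=O)[C@H]1CCCCn2cccc12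
F6 | step 3 | (2R)-2-[(9R)-6,7,8,9-tetrahydro-5H-pyrrolo[1,2-a]azepin-9-yl]butan-1-ol | CC[C@@H](CO)[C@H]1CCCCn2cccc12
F7 | step 4 | ethyl (5R)-4-hydroxy-2-methylidene-5-[(9R)-6,7,8,9-tetrahydro-5H-pyrrolo[1,2-a]azepin-9-yl]heptanoate (C4 epimer mixture) | CC[C@@H](C(O)CC(=C)C(=O)OCC)[C@H]1CCCCn2cccc12
F8 | step 4 | ethyl (5R)-2-methylidene-4-oxo-5-[(9R)-6,7,8,9-tetrahydro-5H-pyrrolo[1,2-a]azepin-9-yl]heptanoate | CC[C@@H](C(=O)CC(=C)C(=O)OCC)[C@H]1CCCCn2cccc12
F9 | step 4 | ethyl (4S,5R)-4-hydroxy-2-methylidene-5-[(9R)-6,7,8,9-tetrahydro-5H-pyrrolo[1,2-a]azepin-9-yl]heptanoate | CC[C@@H]([C@@H](O)CC(=C)C(=O)OCC)[C@H]1CCCCn2cccc12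
F10 | step 8 | 3-carbaldehyde of tetracycle 12 | CC[C@H]1[C@H]2OC(=O)[C@@H](C)[C@H]2c2cc(C=O)n3c2[C@@H]1CCCC3
F11 | step 8 | ethyl (4R)-4-hydroxy-4-(C3 of tetracycle 12)butanoate | CC[C@H]1[C@H]2OC(=O)[C@@H](C)[C@H]2c2cc([C@H](O)CCC(=O)OCC)n3c2[C@@H]1CCCC3
F12 | step 8 | 22-nor target (ring E without the C20 methyl; 18R) | CC[C@H]1[C@H]2OC(=O)[C@@H](C)[C@H]2c2cc([C@H]3CCC(=O)O3)n3c2[C@@H]1CCCC3
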